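Ring A is a phloroglucinol whose only O-methyl (on C7) lies para to the acyl-bearing carbon C4a, flanked by oxygens on C5 and C8a: the imprint of a 4-methoxy-2-pyrone. The route therefore rests on the C4a–C5 disconnection. In one operation, magnesium methoxide opens a 4-methoxy-2-pyrone carrying a CH2–C(=O)–CH=CH–aryl chain at C6 (aryl = 4-benzyloxy-3-methoxymethoxyphenyl) and recloses it by Claisen C-acylation, delivering the aromatic ring A of a 2',6'-dihydroxy-4'-methoxychalcone with the methyl ether already placed. Flavone closure, 5-O-benzylation, C3 hydroxylation, MOM removal, 3,3'-bis-sulfation and hydrogenolysis then give the target, which has no stereocentre.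

Key step: step 5

Remark: the target has no stereocentre and no stereogenic double bond, so the constitution as drawn is the single species to be made; the sulfate esters are drawn as free acids and are carried as triethylammonium salts until the final proton exchange.

Step 1
Reactants: 1 3,4-dihydroxybenzaldehyde
Product: 2 4-(benzyloxy)-3-hydroxybenzaldehyde
Conditions: BnBr (1.05 equiv), NaHCO3, NaI (cat.), DMF, 40 °C
Reagents that add atoms: benzyl bromide, BrCc1ccccc1
Why: The 4-OH, para to the formyl group, is the more acidic phenol, so the weak base should form and alkylate only that phenoxide (regioselective Williamson etherification).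

Step 2
Reactants: 2 4-(benzyloxy)-3-hydroxybenzaldehyde
Product: 3 4-(benzyloxy)-3-(methoxymethoxy)benzaldehyde
Conditions: MOMCl, K2CO3, acetone, 0 °C → rt
Reagents that add atoms: chloromethyl methyl ether, COCCl
Why: The remaining phenoxide is alkylated by the reactive α-chloro ether (Williamson-type acetal formation), giving a base-stable group that can later be removed by mild acid without touching benzyl ethers.

Step 3
Reactants: 3 4-(benzyloxy)-3-(methoxymethoxy)benzaldehyde; 4 diethyl {2-[methoxy(methyl)amino]-2-oxoethyl}phosphonate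
Product: 6 (2E)-3-[4-(benzyloxy)-3-(methoxymethoxy)phenyl]-N-methoxy-N-methylprop-2-enamide, via sodium phosphonate carbanion 5 (not isolated)
Conditions: NaH, THF, 0 °C; then 3, 0 °C → rt
Reagents that add atoms: none
Why: Horner–Wadsworth–Emmons olefination of an aryl aldehyde with an amide-stabilised phosphonate should give the E-alkene through the reversibly formed, thermodynamically preferred oxaphosphetane.

Step 4
Reactants: 7 4-methoxy-6-methyl-2H-pyran-2-one; 6 (2E)-3-[4-(benzyloxy)-3-(methoxymethoxy)phenyl]-N-methoxy-N-methylprop-2-enamide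
Product: 9 6-{(3E)-4-[4-(benzyloxy)-3-(methoxymethoxy)phenyl]-2-oxobut-3-en-1-yl}-4-methoxy-2H-pyran-2-one, via pyranylmethyllithium 8 (not isolated)
Conditions: 7 (2.1 equiv), LiHMDS (2.1 equiv), THF, −78 °C; then 6, −78 → −30 °C; aq. NH4Cl
Reagents that add atoms: none
Why: LiHMDS can remove only the vinylogous C6-methyl proton of the pyrone (the ring C–H bonds are beyond its basicity), and the extended enolate should add 1,2 to the Weinreb amide, whose chelated tetrahedral adduct persists until the quench and so prevents over-addition and proton transfer from the acidic product (Weinreb ketone synthesis, C-acylation of a pyrone dienolate).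

Step 5
Reactants: 9 6-{(3E)-4-[4-(benzyloxy)-3-(methoxymethoxy)phenyl]-2-oxobut-3-en-1-yl}-4-methoxy-2H-pyran-2-one
Product: 11 (2E)-3-[4-(benzyloxy)-3-(methoxymethoxy)phenyl]-1-(2,6-dihydroxy-4-methoxyphenyl)prop-2-en-1-one, via ring-opened triketo ester 10 (not isolated)
Conditions: Mg(OMe)2 (8 equiv), MeOH, reflux; cold 1 M HCl to pH 4
Reagents that add atoms: none
Why: Methoxide adds to the lactone carbonyl and the ring opens to the magnesium enolate of methyl ester 10, in which the 5,7-diketone is chelated and the ester stays cis to the C4 methylene across the enol-ether double bond inherited from the pyrone. The central carbon of the chelated diketone (future C4a) then attacks the ester carbonyl (future C5) in a 6-exo-trig Claisen (Dieckmann-type) C-acylation, methoxide leaves, and double enolisation aromatises ring A. The closest known reaction type is the base-mediated opening and Claisen recyclisation of 6-(2-oxoalkyl)-4-methoxy-2-pyrones and 3,5,7-triketo esters to acylphloroglucinols, the laboratory parallel of the chalcone synthase cyclisation. No stereocentre is formed and the E-alkene of the cinnamoyl unit is carried through unchanged. The step needs mode selectivity for Claisen closure over aldol closure (C2 onto the C7 ketone, giving a resorcylate); Mg2+ chelation makes the diketone's central carbon the nucleophile and activates the ester, the ester rather than carboxylate state of C1 keeps it acylating, and the O-methyl enol ether keeps C2 from acting as a β-keto-ester nucleophile. The lactone carbonyl oxygen and ring oxygen become the two equivalent ortho hydroxyls and the enol-ether carbon becomes C7–OMe, so the later choice of which hydroxyl closes ring C is degenerate.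

Step 6
Reactants: 11 (2E)-3-[4-(benzyloxy)-3-(methoxymethoxy)phenyl]-1-(2,6-dihydroxy-4-methoxyphenyl)prop-2-en-1-one
Product: 13 2-[4-(benzyloxy)-3-(methoxymethoxy)phenyl]-5-hydroxy-7-methoxy-4H-chromen-4-one, via flavanone 12 (not isolated)
Conditions: pyridine, 90 °C; then I2 (1.1 equiv), 95 °C; aq. Na2S2O3
Reagents that add atoms: none
Why: In hot pyridine the 2',6'-dihydroxychalcone should close by oxa-Michael addition to the racemic 5-hydroxyflavanone, whose C2 stereocentre is erased when iodine dehydrogenates the C2–C3 bond (the iodine–pyridine flavanone-to-flavone oxidation known for 5-hydroxyflavanones bearing acetal groups), and the basic medium keeps the MOM acetal away from the HI that hot I2/DMSO would liberate.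

Step 7
Reactants: 13 2-[4-(benzyloxy)-3-(methoxymethoxy)phenyl]-5-hydroxy-7-methoxy-4H-chromen-4-one
Product: 14 5-(benzyloxy)-2-[4-(benzyloxy)-3-(methoxymethoxy)phenyl]-7-methoxy-4H-chromen-4-one
Conditions: BnBr, K2CO3, Bu4NI (cat.), DMF, 70 °C
Reagents that add atoms: benzyl bromide, BrCc1ccccc1
Why: The 5-OH is the only free hydroxyl, and although it is hydrogen-bonded to the C4 carbonyl, warming with iodide catalysis should drive its Williamson benzylation, removing the acidic proton before the lithiation.

Step 8
Reactants: 14 5-(benzyloxy)-2-[4-(benzyloxy)-3-(methoxymethoxy)phenyl]-7-methoxy-4H-chromen-4-one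
Product: 17 5-(benzyloxy)-2-[4-(benzyloxy)-3-(methoxymethoxy)phenyl]-3-hydroxy-7-methoxy-4H-chromen-4-one, via 3-lithioflavone 15 (not isolated), via dimethyl flavon-3-ylboronate 16 (not isolated)
Conditions: LDA, THF, −78 °C; B(OMe)3, −78 → 0 °C; AcOH, 30% H2O2, 0 °C → rt
Reagents that add atoms: hydrogen peroxide, OO
Why: The C3–H of a 5,7-dialkoxyflavone is removed by LDA at −78 °C with carbonyl direction, the vinyllithium is trapped as the borate, and peroxide oxidises the C–B bond to C–OH (lithiation–borylation–oxidation, an established flavone-to-flavonol conversion), conditions under which benzyl and MOM ethers should stay intact.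

Step 9
Reactants: 17 5-(benzyloxy)-2-[4-(benzyloxy)-3-(methoxymethoxy)phenyl]-3-hydroxy-7-methoxy-4H-chromen-4-one
Product: 18 5-(benzyloxy)-2-[4-(benzyloxy)-3-hydroxyphenyl]-3-hydroxy-7-methoxy-4H-chromen-4-one
Conditions: 3 M HCl (cat.), MeOH–THF, 45 °C
Reagents that add atoms: none
Why: Acid-catalysed transacetalisation of the aryl MOM ether to methanol should free the 3'-OH under conditions too mild to cleave the benzyl ethers.

Step 10
Reactants: 18 5-(benzyloxy)-2-[4-(benzyloxy)-3-hydroxyphenyl]-3-hydroxy-7-methoxy-4H-chromen-4-one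
Product: 19 5-(benzyloxy)-2-[4-(benzyloxy)-3-(sulfooxy)phenyl]-7-methoxy-4-oxo-4H-chromen-3-yl hydrogen sulfate (handled as its bis(triethylammonium) salt)
Conditions: SO3·NMe3 (8 equiv), Et3N, DMF, 55 °C
Reagents that add atoms: sulfur trioxide–trimethylamine complex, C[N+](C)(C)S(=O)(=O)[O-]
Why: The only two free hydroxyls (the enolic 3-OH and the phenolic 3'-OH) should be O-sulfonated by excess amine–SO3 complex, so the sulfation pattern is fixed by the protecting groups and not by reagent selectivity.

Step 11
Reactants: 19 5-(benzyloxy)-2-[4-(benzyloxy)-3-(sulfooxy)phenyl]-7-methoxy-4-oxo-4H-chromen-3-yl hydrogen sulfate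
Product: 20 target
Conditions: H2 (1 atm), 10% Pd/C, MeOH–THF, rt; then Dowex 50W (H+), 0 °C, freeze-dry
Reagents that add atoms: none
Why: Palladium-catalysed hydrogenolysis should cleave both aryl benzyl ethers while aryl sulfate monoesters and the flavonol core are inert to these neutral conditions, and a cold proton exchange then gives the acid form.

Compound list
1 | 3,4-dihydroxybenzaldehyde | O=Cc1ccc(O)c(O)c1 | starting material
2 | 4-(benzyloxy)-3-hydroxybenzaldehyde | O=Cc1ccc(OCc2ccccc2)c(O)c1 | intermediate
3 | 4-(benzyloxy)-3-(methoxymethoxy)benzaldehyde | O=Cc1ccc(OCc2ccccc2)c(OCOC)c1 | intermediate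
4 | diethyl {2-[methoxy(methyl)amino]-2-oxoethyl}phosphonate | CCOP(=O)(OCC)CC(=O)N(C)OC | starting material
5 | sodium salt of the α-carbanion of phosphonate 4 | CCOP(=O)(OCC)[CH-]C(=O)N(C)OC.[Na+] | intermediate
6 | (2E)-3-[4-(benzyloxy)-3-(methoxymethoxy)phenyl]-N-methoxy-N-methylprop-2-enamide | CON(C)C(=O)/C=C/c1ccc(OCc2ccccc2)c(OCOC)c1 | intermediate
7 | 4-methoxy-6-methyl-2H-pyran-2-one | COc1cc(C)oc(=O)c1 | starting material
8 | (4-methoxy-2-oxo-2H-pyran-6-yl)methyllithium | [Li]Cc1cc(OC)cc(=O)o1 | intermediate
9 | 6-{(3E)-4-[4-(benzyloxy)-3-(methoxymethoxy)phenyl]-2-oxobut-3-en-1-yl}-4-methoxy-2H-pyran-2-one | COc1cc(CC(=O)/C=C/c2ccc(OCc3ccccc3)c(OCOC)c2)oc(=O)c1 | intermediate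
10 | methyl (2E,8E)-9-[4-(benzyloxy)-3-(methoxymethoxy)phenyl]-3-methoxy-5,7-dioxonona-2,8-dienoate (present as its magnesium enolate) | COC(=O)/C=C(/OC)CC(=O)CC(=O)/C=C/c1ccc(OCc2ccccc2)c(OCOC)c1 | intermediate
11 | (2E)-3-[4-(benzyloxy)-3-(methoxymethoxy)phenyl]-1-(2,6-dihydroxy-4-methoxyphenyl)prop-2-en-1-one | COc1cc(O)c(C(=O)/C=C/c2ccc(OCc3ccccc3)c(OCOC)c2)c(O)c1 | intermediate
12 | (±)-2-[4-(benzyloxy)-3-(methoxymethoxy)phenyl]-5-hydroxy-7-methoxy-2,3-dihydro-4H-chromen-4-one (racemic at C2) | COc1cc(O)c2C(=O)CC(Oc2c1)c1ccc(OCc2ccccc2)c(OCOC)c1 | intermediate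
13 | 2-[4-(benzyloxy)-3-(methoxymethoxy)phenyl]-5-hydroxy-7-methoxy-4H-chromen-4-one | COc1cc(O)c2c(=O)cc(-c3ccc(OCc4ccccc4)c(OCOC)c3)oc2c1 | intermediate
14 | 5-(benzyloxy)-2-[4-(benzyloxy)-3-(methoxymethoxy)phenyl]-7-methoxy-4H-chromen-4-one | COc1cc(OCc2ccccc2)c2c(=O)cc(-c3ccc(OCc4ccccc4)c(OCOC)c3)oc2c1 | intermediate
15 | 3-lithio derivative of flavone 14 | COc1cc(OCc2ccccc2)c2c(=O)c([Li])c(-c3ccc(OCc4ccccc4)c(OCOC)c3)oc2c1 | intermediate
16 | dimethyl {5-(benzyloxy)-2-[4-(benzyloxy)-3-(methoxymethoxy)phenyl]-7-methoxy-4-oxo-4H-chromen-3-yl}boronate (from the lithium trimethoxyborate on acidification) | COB(OC)c1c(-c2ccc(OCc3ccccc3)c(OCOC)c2)oc2cc(OC)cc(OCc3ccccc3)c2c1=O | intermediate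
17 | 5-(benzyloxy)-2-[4-(benzyloxy)-3-(methoxymethoxy)phenyl]-3-hydroxy-7-methoxy-4H-chromen-4-one | COc1cc(OCc2ccccc2)c2c(=O)c(O)c(-c3ccc(OCc4ccccc4)c(OCOC)c3)oc2c1 | intermediate
18 | 5-(benzyloxy)-2-[4-(benzyloxy)-3-hydroxyphenyl]-3-hydroxy-7-methoxy-4H-chromen-4-one | COc1cc(OCc2ccccc2)c2c(=O)c(O)c(-c3ccc(OCc4ccccc4)c(O)c3)oc2c1 | intermediate
19 | 5-(benzyloxy)-2-[4-(benzyloxy)-3-(sulfooxy)phenyl]-7-methoxy-4-oxo-4H-chromen-3-yl hydrogen sulfate | COc1cc(OCc2ccccc2)c2c(=O)c(OS(=O)(=O)O)c(-c3ccc(OCc4ccccc4)c(OS(=O)(=O)O)c3)oc2c1 | intermediate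
20 | 5-hydroxy-2-[4-hydroxy-3-(sulfooxy)phenyl]-7-methoxy-4-oxo-4H-chromen-3-yl hydrogen sulfate | COc1cc(O)c2c(=O)c(OS(=O)(=O)O)c(-c3ccc(O)c(OS(=O)(=O)O)c3)oc2c1 | target

Total step count: 11
Longest linear sequence: 11 steps (1 → 20); phosphonate 4 and pyrone 7 enter as purchased materials.

Steps most likely to fail

Step 5. The ring-opened chain may close in the wrong mode (aldol attack of C2 on the C7 ketone, leading to a resorcylate). Methoxide or the new phenoxide may also add to the enone, draining material into adducts or premature flavanone. Fallback: ring A formation is decoupled from the enone. Setting out from pyrone 7, the anion 8 is acylated with N-methoxy-N-methylacetamide to give 4-methoxy-6-(2-oxopropyl)-2H-pyran-2-one F1. The same magnesium methoxide closure on this simple ketone gives 1-(2,6-dihydroxy-4-methoxyphenyl)ethan-1-one F2, which can also be bought if the Claisen mode itself is the obstacle. Claisen–Schmidt condensation of F2 with aldehyde 3 (aq. KOH, EtOH, rt) then returns to the route at chalcone 11.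

Step 6. Iodine may substitute the electron-rich ring A (C6/C8) faster than it dehydrogenates C2–C3, or the flavanone may reopen and stall the oxidation. Fallback: ring C is closed and C3 is oxygenated in one operation without iodine. Setting out from chalcone 11, mono-O-benzylation (BnBr 1.05 equiv, K2CO3, acetone, reflux; the two hydroxyls are equivalent and the second stays chelated) gives (2E)-1-[2-(benzyloxy)-6-hydroxy-4-methoxyphenyl]-3-[4-(benzyloxy)-3-(methoxymethoxy)phenyl]prop-2-en-1-one F3. Algar–Flynn–Oyamada oxidation (30% H2O2, aq. NaOH, MeOH–THF, 0 °C → rt) converts F3 into flavonol 17, where the route is rejoined with steps 6–8 bypassed.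

Step 4. The soft pyrone anion may add in conjugate fashion to the cinnamoyl amide, or proton transfer from partly collapsed adduct may quench the anion and leave amide unreacted. Fallback: the C–C bond is made by carbonyl addition to an aldehyde and the ketone is generated afterwards. Setting out from aldehyde 3, Wittig homologation with (triphenylphosphoranylidene)acetaldehyde (toluene, 80 °C) gives (2E)-3-[4-(benzyloxy)-3-(methoxymethoxy)phenyl]prop-2-enal F4. 1,2-Addition of pyranylmethyllithium 8 (THF, −78 °C) gives racemic 6-{(3E)-4-[4-(benzyloxy)-3-(methoxymethoxy)phenyl]-2-hydroxybut-3-en-1-yl}-4-methoxy-2H-pyran-2-one F5. Oxidation of the allylic alcohol with MnO2 (CH2Cl2, rt) returns to the route at pyrone 9.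

Further compounds
F1 | step 5 | 4-methoxy-6-(2-oxopropyl)-2H-pyran-2-one | COc1cc(CC(C)=O)oc(=O)c1
F2 | step 5 | 1-(2,6-dihydroxy-4-methoxyphenyl)ethan-1-one | COc1cc(O)c(C(C)=O)c(O)c1
F3 | step 6 | (2E)-1-[2-(benzyloxy)-6-hydroxy-4-methoxyphenyl]-3-[4-(benzyloxy)-3-(methoxymethoxy)phenyl]prop-2-en-1-one | COc1cc(O)c(C(=O)/C=C/c2ccc(OCc3ccccc3)c(OCOC)c2)c(OCc2ccccc2)c1
F4 | step 4 | (2E)-3-[4-(benzyloxy)-3-(methoxymethoxy)phenyl]prop-2-enal | O=C/C=C/c1ccc(OCc2ccccc2)c(OCOC)c1
F5 | step 4 | (±)-6-{(3E)-4-[4-(benzyloxy)-3-(methoxymethoxy)phenyl]-2-hydroxybut-3-en-1-yl}-4-methoxy-2H-pyran-2-one | COc1cc(CC(O)/C=C/c2ccc(OCc3ccccc3)c(OCOC)c2)oc(=O)c1
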